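The C9–C11 bond is formed in step 16 by a one-pot ketal exchange and Claisen rearrangement that joins a ring-B allylic alcohol to a 2-ethoxydienoate. The route has 19 steps, 16 in the longest linear sequence.

**Retrosynthetic overview**
1. Endgame: both angelates are put on the free 2α,3α-diol last with a mixed anhydride, after an acetonide is removed.
2. Key disconnection C9–C11: C12(=O)–C11–C9–C8=C7 is a γ,δ-unsaturated ketone whose alkene is the ring-B enal C7=C8–C17HO. This Claisen retron leads back to a ring-B allylic alcohol (7β-OH, C8=C9, 8-CHO; a cyclic Morita–Baylis–Hillman-type alcohol) and methyl (2Z)-4-ethoxy-3-methylpenta-2,4-dienoate, joined and rearranged in one operation.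
3. The allylic alcohol comes from a trans-decal-7-one (C8 formylation, dehydrogenation, 1,2-reduction, selective oxidation). The ketone comes from a Δ5-alkene (allylic oxidation at C7; dissolving-metal reduction sets C5).
4. The 2α,3α-diol comes from a Δ2-alkene (α-face dihydroxylation), which comes from the C3 ketone. The C4 gem-dimethyl group is set by deconjugative methylation. The dienoate comes from methyl but-2-ynoate (hydroiodination, Stille coupling).
5. Ring order: ring B is bought as 2-methylcyclohexanone. Ring A is closed by an asymmetric Robinson annulation (sets C10). No ring is formed later.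

Key step: step 16

Remark on the chemistry (numbering): labdane numbering is used.
- Ring A = C1, C2, C3, C4, C5, C10. Ring B = C5, C6, C7, C8, C9, C10.
- C11–C15 = chain on C9, and C16 = methyl on C13.
- C17 = carbon on C8. C18/C19 = methyls on C4. C20 = methyl on C10.
- β = the face that carries C20; α = the opposite face.

**Step 1**
Reactants: 1 2-methylcyclohexanone (racemic); 2 (R)-1-phenylethylamine; 3 methyl vinyl ketone
Product: 6 (S)-2-methyl-2-(3-oxobutyl)cyclohexanone, via imine 4 (not isolated), via alkylated imine 5 (not isolated)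
Conditions: 1, 2, TsOH (cat.), toluene, reflux, Dean–Stark; then 3, 40 °C; then aq. AcOH, rt
Reagents that add atoms: water, O
Why: Asymmetric Michael addition of a chiral imine through its more substituted secondary enamine tautomer (first half of a Robinson annulation), in which C–C bond formation and N–H transfer occur in a compact cyclic transition state on the enamine face away from the phenyl group, so that the quaternary centre C10 is set as S before mild hydrolysis frees the diketone.

**Step 2**
Reactants: 6 (S)-2-methyl-2-(3-oxobutyl)cyclohexanone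
Product: 7 (S)-4a-methyl-4,4a,5,6,7,8-hexahydronaphthalen-2(3H)-one (10-methyl-Δ4-octal-3-one)
Conditions: NaOMe (cat.), MeOH, 60 °C
Reagents that add atoms: none
Why: Intramolecular aldol condensation (second half of the Robinson annulation) closes ring A by attack of the methyl ketone enolate (C4) on the ring ketone (C5), and C10 carries no acidic hydrogen and stays untouched.

**Step 3**
Reactants: 7 (S)-10-methyl-Δ4-octal-3-one
Product: 8 (S)-1,1,4a-trimethyl-3,4,4a,5,6,7-hexahydronaphthalen-2(1H)-one (4,4,10-trimethyl-Δ5-octal-3-one)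
Conditions: KOt-Bu, MeI, t-BuOH, rt
Reagents that add atoms: iodomethane, CI
Why: Deconjugative double α-alkylation of the extended enolate places both methyl groups on C4 and moves the alkene to C5=C6, where it later serves as the handle for C7.

**Step 4**
Reactants: 8 4,4,10-trimethyl-Δ5-octal-3-one
Product: 9 3-(trifluoromethanesulfonyloxy)-4,4,10-trimethyl-Δ2,Δ5-hexalin
Conditions: KHMDS, PhNTf2, THF, −78 °C to 0 °C
Reagents that add atoms: N-phenylbis(trifluoromethanesulfonimide), O=S(=O)(N(c1ccccc1)S(=O)(=O)C(F)(F)F)C(F)(F)F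
Why: Enol triflate formation is regiochemically unambiguous because C4 is quaternary and only the C2 enolate can form.

**Step 5**
Reactants: 9 Δ2-enol triflate
Product: 10 4,4,10-trimethyl-Δ2,Δ5-hexalin [(S)-1,1,4a-trimethyl-1,4,4a,5,6,7-hexahydronaphthalene]
Conditions: Pd(OAc)2 (cat.), PPh3, HCO2H, Et3N, DMF, 60 °C
Reagents that add atoms: none
Why: Palladium-catalysed formate reduction of an enol triflate (oxidative addition, decarboxylation of the palladium formate, reductive elimination) replaces OTf by H without moving either alkene.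

**Step 6**
Reactants: 10 4,4,10-trimethyl-Δ2,Δ5-hexalin
Product: 11 4,4,10-trimethyl-Δ5-octalin-2α,3α-diol
Conditions: OsO4 (cat.), NMO, acetone/H2O, rt
Reagents that add atoms: N-methylmorpholine N-oxide, C[N+]1([O-])CCOCC1; water, O; osmium tetroxide (catalytic oxygen carrier), O=[Os](=O)(=O)=O
Why: Catalytic OsO4/NMO syn-dihydroxylation should touch only the cis-disubstituted C2=C3 bond, because C5=C6 is trisubstituted and flanked by two quaternary carbons, and should come from the α face, because the axial methyls C19 and C20 cover the β face, which sets C2 and C3 as the 2α,3α-cis-diol.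

**Step 7**
Reactants: 11 Δ5-octalin-2α,3α-diol
Product: 12 2α,3α-isopropylidenedioxy-4,4,10-trimethyl-Δ5-octalin
Conditions: Me2C(OMe)2, PPTS (cat.), CH2Cl2, rt
Reagents that add atoms: 2,2-dimethoxypropane, COC(C)(C)OC
Why: Acid-catalysed transketalisation gives the cis-fused acetonide of the equatorial/axial cis-diol, a group that withstands oxidants, dissolving metal, base and hydride.

**Step 8**
Reactants: 12 acetonide of the Δ5-octalin diol
Product: 13 2α,3α-isopropylidenedioxy-4,4,10-trimethyl-Δ5-octal-7-one
Conditions: Rh2(cap)4 (cat.), t-BuOOH (aq.), DCE, 40 °C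
Reagents that add atoms: tert-butyl hydroperoxide, CC(C)(C)OO
Why: Dirhodium caprolactamate/TBHP allylic oxidation, the reaction type used to turn Δ5-steroids into Δ5-7-ketones, has only one site here because C7 is the only allylic position that bears hydrogen (C4 and C10 are quaternary).

**Step 9**
Reactants: 13 Δ5-octal-7-one acetonide
Product: 14 2α,3α-isopropylidenedioxy-4,4,10-trimethyl-trans-decal-7-one (5α-H)
Conditions: Li, NH3(l)/THF, −78 °C; then NH4Cl
Reagents that add atoms: none
Why: Dissolving-metal (Birch-type) enone reduction protonates the β-carbon C5 axially to ring B in the chair-like trans-fused arrangement, which sets 5α-H, and the lithium enolate shields C7 from over-reduction until the quench.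

**Step 10**
Reactants: 14 trans-decal-7-one acetonide
Product: 15 8-[(Z)-hydroxymethylene] derivative of 14
Conditions: NaH, HCO2Et, THF, 0 °C to rt; then AcOH
Reagents that add atoms: ethyl formate, CCOC=O
Why: Crossed Claisen condensation (formylation) under equilibrating conditions goes to C8, as in the C2 formylation of 3-oxo-5α-steroids, because C6 is shielded by C5 and the C4 gem-dimethyl group.

**Step 11**
Reactants: 15 8-hydroxymethylene-7-ketone
Product: 16 2α,3α-isopropylidenedioxy-4,4,10-trimethyl-7-oxo-trans-Δ8(9)-octalin-8-carbaldehyde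
Conditions: DDQ, 1,4-dioxane, rt
Reagents that add atoms: none
Why: DDQ dehydrogenation of a 2-hydroxymethylene ketone proceeds by hydride abstraction from the axial C9–H that is vinylogous to the enol oxygen, the reaction type that gives 2-formyl-Δ1-3-oxo steroids, so that the new alkene can only be C8=C9.

**Step 12**
Reactants: 16 8-formyl-Δ8(9)-en-7-one
Product: 17 2α,3α-isopropylidenedioxy-8-(hydroxymethyl)-4,4,10-trimethyl-trans-Δ8(9)-octalin-7β-ol
Conditions: NaBH4, CeCl3·7H2O, MeOH, −78 °C to 0 °C
Reagents that add atoms: none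
Why: Luche reduction should add hydride 1,2 to both carbonyl groups, and at C7 the hydride enters along the axial α trajectory, which sets the pseudoequatorial 7β-hydroxyl that later steers C9.

**Step 13**
Reactants: 17 7β,17-diol
Product: 18 2α,3α-isopropylidenedioxy-7β-hydroxy-4,4,10-trimethyl-trans-Δ8(9)-octalin-8-carbaldehyde
Conditions: TEMPO (cat.), PhI(OAc)2, CH2Cl2, rt
Reagents that add atoms: none
Why: Oxoammonium (TEMPO/PhI(OAc)2) oxidation distinguishes the primary allylic C17 alcohol from the secondary 7β-alcohol on steric grounds and stops at the aldehyde.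

**Step 14**
Reactants: 19 methyl but-2-ynoate
Product: 20 methyl (Z)-3-iodobut-2-enoate
Conditions: NaI, AcOH, 115 °C
Reagents that add atoms: sodium iodide, [Na+].[I-]
Why: Conjugate hydroiodination of an ynoate occurs by anti addition of iodide and proton, which places iodine cis to the ester and thereby fixes the later C13=C14 Z geometry.

**Step 15**
Reactants: 20 methyl (Z)-3-iodobut-2-enoate; 21 tributyl(1-ethoxyvinyl)stannane
Product: 22 methyl (2Z)-4-ethoxy-3-methylpenta-2,4-dienoate
Conditions: Pd(PPh3)4 (cat.), CuI (cat.), DMF, 50 °C; Et3N-buffered work-up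
Reagents that add atoms: none
Why: Stille coupling of a vinyl iodide with the 1-ethoxyvinyl stannane proceeds with retention of the alkene geometry, and a non-acidic work-up keeps the enol ether.

**Step 16**
Reactants: 18 7β-hydroxy-Δ8(9)-octalin-8-carbaldehyde acetonide; 22 methyl (2Z)-4-ethoxy-3-methylpenta-2,4-dienoate
Product: 25 methyl (13Z)-2α,3α-isopropylidenedioxy-12,17-dioxolabda-7,13-dien-15-oate, via mixed ketal 23 (not isolated), via allyl dienyl ether 24 (not isolated)
Conditions: 22 (4 equiv), 2,4-dinitrophenol (cat.), BHT (trace), xylene, 135 °C, EtOH removed over 5 Å MS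
Reagents that add atoms: none
Why: Acid-catalysed addition of the 7β-hydroxyl of 18 to the enol-ether carbon C12 of 22 gives mixed ketal 23, loss of ethanol gives allyl dienyl ether 24, and 24 undergoes a [3,3]-sigmatropic shift over C11=C12–O–C7–C8=C9 that makes C9–C11, moves the ring alkene to C7=C8 in conjugation with the formyl group and releases the C12 ketone. The closest known reaction types are the Saucy–Marbet (ketal) Claisen rearrangement of allylic alcohols with 2-alkoxypropenes and 2-alkoxy-1,3-dienes, which gives α-methyl enones, and the orthoester Claisen rearrangement of Morita–Baylis–Hillman alcohols. No ring is closed: the only cycle is the six-membered pericyclic transition state, for which ring B has to adopt a boat-like shape so that the C7–O bond becomes pseudoaxial. The single new stereocentre C9 is controlled by suprafacial 1,3-chirality transfer from C7, so the 7β C–O bond is exchanged for a 9β C–C bond and H-9 ends α, on the very face (that of C20) which an untethered nucleophile would avoid. Regioselectivity is secured because C12 has removable hydrogens only on C11 (C13 is sp2) and 18 has a single free hydroxyl, while the formyl group on C8 (position 5 of the allyl vinyl ether) and the alkenyl group on C12 (position 2) lower the barrier and ethanol removal plus irreversible C=O formation pull the equilibria forward. The C13=C14 Z geometry takes no part in the bond reorganisation, and only a weak acid is present.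

**Step 17**
Reactants: 25 acetonide-protected labdane keto ester
Product: 26 methyl (13Z)-2α,3α-dihydroxy-12,17-dioxolabda-7,13-dien-15-oate
Conditions: TFA/H2O, CH2Cl2, 0 °C
Reagents that add atoms: none
Why: Brief acid hydrolysis of the cis-fused acetonide at low temperature should leave the enal, the Z-enedicarbonyl unit and the methyl ester intact, and no stereocentre is acid-labile.

**Step 18**
Reactants: 27 angelic acid [(Z)-2-methylbut-2-enoic acid]; 28 2,4,6-trichlorobenzoyl chloride
Product: 29 angelic 2,4,6-trichlorobenzoic anhydride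
Conditions: Et3N, toluene, rt; filtration
Reagents that add atoms: none
Why: Yamaguchi-type mixed anhydride formation activates angelic acid without an acid chloride stage and without a nucleophilic catalyst, the two usual causes of Z to E isomerisation.

**Step 19**
Reactants: 26 2α,3α-diol; 29 angelic 2,4,6-trichlorobenzoic anhydride
Product: 30 methyl (13Z)-2α,3α-bis(angeloyloxy)-12,17-dioxolabda-7,13-dien-15-oate (CNP0141070.1)
Conditions: 29 (excess), 2,6-lutidine, toluene, 80 °C
Reagents that add atoms: none
Why: Acylation by the Yamaguchi-type mixed anhydride takes place at the less shielded angeloyl carbonyl, the established way to make angelates of hindered alcohols with retention of the Z geometry, and it esterifies first the equatorial 2α- and then the axial 3α-hydroxyl without touching a stereocentre.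

**Compound list**
1 | 2-methylcyclohexanone (racemic) | CC1CCCCC1=O | starting material
2 | (R)-1-phenylethylamine | C[C@@H](N)c1ccccc1 | starting material
3 | methyl vinyl ketone | C=CC(C)=O | starting material
4 | N-[(R)-1-phenylethyl]imine of 2-methylcyclohexanone | CC1CCCCC1=N[C@H](C)c1ccccc1 | intermediate
5 | N-[(R)-1-phenylethyl]imine of (S)-2-methyl-2-(3-oxobutyl)cyclohexanone | CC(=O)CC[C@]1(C)CCCCC1=N[C@H](C)c1ccccc1 | intermediate
6 | (S)-2-methyl-2-(3-oxobutyl)cyclohexanone | CC(=O)CC[C@]1(C)CCCCC1=O | intermediate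
7 | (S)-4a-methyl-4,4a,5,6,7,8-hexahydronaphthalen-2(3H)-one | O=C1CC[C@]2(C)CCCCC2=C1 | intermediate
8 | (S)-1,1,4a-trimethyl-3,4,4a,5,6,7-hexahydronaphthalen-2(1H)-one | O=C1CC[C@]2(C)CCCC=C2C1(C)C | intermediate
9 | 3-(trifluoromethanesulfonyloxy)-4,4,10-trimethyl-Δ2,Δ5-hexalin | O=S(=O)(OC1=CC[C@]2(C)CCCC=C2C1(C)C)C(F)(F)F | intermediate
10 | 4,4,10-trimethyl-Δ2,Δ5-hexalin | C1=CC[C@]2(C)CCCC=C2C1(C)C | intermediate
11 | 4,4,10-trimethyl-Δ5-octalin-2α,3α-diol | O[C@@H]1[C@H](O)C[C@]2(C)CCCC=C2C1(C)C | intermediate
12 | 2α,3α-isopropylidenedioxy-4,4,10-trimethyl-Δ5-octalin | CC1(C)O[C@@H]2C[C@]3(C)CCCC=C3C(C)(C)[C@@H]2O1 | intermediate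
13 | 2α,3α-isopropylidenedioxy-4,4,10-trimethyl-Δ5-octal-7-one | CC1(C)O[C@@H]2C[C@]3(C)CCC(=O)C=C3C(C)(C)[C@@H]2O1 | intermediate
14 | 2α,3α-isopropylidenedioxy-4,4,10-trimethyl-trans-decal-7-one (5α-H) | CC1(C)O[C@@H]2C[C@]3(C)CCC(=O)C[C@H]3C(C)(C)[C@@H]2O1 | intermediate
15 | 8-[(Z)-hydroxymethylene] derivative of 14 | CC1(C)O[C@@H]2C[C@]3(C)C/C(=C/O)C(=O)C[C@H]3C(C)(C)[C@@H]2O1 | intermediate
16 | 2α,3α-isopropylidenedioxy-4,4,10-trimethyl-7-oxo-trans-Δ8(9)-octalin-8-carbaldehyde | CC1(C)O[C@@H]2C[C@]3(C)C=C(C=O)C(=O)C[C@H]3C(C)(C)[C@@H]2O1 | intermediate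
17 | 2α,3α-isopropylidenedioxy-8-(hydroxymethyl)-4,4,10-trimethyl-trans-Δ8(9)-octalin-7β-ol | CC1(C)O[C@@H]2C[C@]3(C)C=C(CO)[C@@H](O)C[C@H]3C(C)(C)[C@@H]2O1 | intermediate
18 | 2α,3α-isopropylidenedioxy-7β-hydroxy-4,4,10-trimethyl-trans-Δ8(9)-octalin-8-carbaldehyde | CC1(C)O[C@@H]2C[C@]3(C)C=C(C=O)[C@@H](O)C[C@H]3C(C)(C)[C@@H]2O1 | intermediate
19 | methyl but-2-ynoate | CC#CC(=O)OC | starting material
20 | methyl (Z)-3-iodobut-2-enoate | C/C(I)=C/C(=O)OC | intermediate
21 | tributyl(1-ethoxyvinyl)stannane | C=C(OCC)[Sn](CCCC)(CCCC)CCCC | starting material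
22 | methyl (2Z)-4-ethoxy-3-methylpenta-2,4-dienoate | C=C(OCC)/C(C)=C\C(=O)OC | intermediate
23 | mixed ethyl/7β-decalinyl ketal of methyl (Z)-3-methyl-4-oxopent-2-enoate (ketal carbon unassigned) | CC1(C)O[C@@H]2C[C@]3(C)C=C(C=O)[C@@H](OC(C)(OCC)/C(C)=C\C(=O)OC)C[C@H]3C(C)(C)[C@@H]2O1 | intermediate
24 | 7β-O-[(3Z)-5-methoxy-3-methyl-5-oxopenta-1,3-dien-2-yl] ether of 18 (allyl dienyl ether) | CC1(C)O[C@@H]2C[C@]3(C)C=C(C=O)[C@@H](OC(=C)/C(C)=C\C(=O)OC)C[C@H]3C(C)(C)[C@@H]2O1 | intermediate
25 | methyl (13Z)-2α,3α-isopropylidenedioxy-12,17-dioxolabda-7,13-dien-15-oate | CC1(C)O[C@@H]2C[C@]3(C)[C@@H](CC(=O)/C(C)=C\C(=O)OC)C(C=O)=CC[C@H]3C(C)(C)[C@@H]2O1 | intermediate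
26 | methyl (13Z)-2α,3α-dihydroxy-12,17-dioxolabda-7,13-dien-15-oate | O[C@@H]1[C@H](O)C[C@]2(C)[C@@H](CC(=O)/C(C)=C\C(=O)OC)C(C=O)=CC[C@H]2C1(C)C | intermediate
27 | angelic acid | C/C=C(/C)C(=O)O | starting material
28 | 2,4,6-trichlorobenzoyl chloride | O=C(Cl)c1c(Cl)cc(Cl)cc1Cl | starting material
29 | angelic 2,4,6-trichlorobenzoic anhydride | C/C=C(/C)C(=O)OC(=O)c1c(Cl)cc(Cl)cc1Cl | intermediate
30 | methyl (13Z)-2α,3α-bis(angeloyloxy)-12,17-dioxolabda-7,13-dien-15-oate (CNP0141070.1) | C/C=C(/C)C(=O)O[C@@H]1[C@H](OC(=O)/C(C)=C\C)C[C@]2(C)[C@@H](CC(=O)/C(C)=C\C(=O)OC)C(C=O)=CC[C@H]2C1(C)C | target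

Total step count: 19. Longest linear sequence: 16 steps (1–13, 16, 17, 19).

**Steps most likely to fail**

**Step 16 (exchange/Claisen union).**
- What may go wrong:
  - ketal exchange may be slow at the hindered, hydrogen-bonded 7β-hydroxyl;
  - the cis ester may capture the oxocarbenium ion;
  - the enol ether may be lost by a retro-ene path, or the alcohol may dehydrate to the dienal;
  - acid or heat may cause Z to E isomerisation before the boat-like [3,3] shift on the hindered β face takes place.
- Fallback: a Carroll rearrangement. The tether is an ester formed under neutral conditions and leaves as CO2. It sets out from 20 and 18 and comes back at 25.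
  - Palladium-catalysed hydroxycarbonylation of 20 (CO, H2O, Et3N) should give (2Z)-4-methoxy-2-methyl-4-oxobut-2-enoic acid F1.
  - Coupling with Meldrum's acid (DCC, DMAP) should give the acyl Meldrum's acid F2.
  - Heating F2 with 18 in toluene releases the acylketene, which the 7β-hydroxyl traps as the allyl β-keto ester F3.
  - Further heating in xylene takes the enol of F3 through the same suprafacial [3,3] shift to the β-keto acid F4, which loses CO2 in the flask and rejoins the route at 25.

**Step 19 (double angeloylation).**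
- What may go wrong:
  - acylation of the axial 3α-hydroxyl next to the gem-dimethyl group may be incomplete;
  - angelate may isomerise to tiglate on forcing;
  - the Z-enedicarbonyl chain may erode during long heating.
- Fallback: the esters are installed before the side chain exists and the union becomes the last step. It sets out from 16 and comes back at 30.
  - Aqueous TFA should give the 2α,3α-dihydroxy formyl enone F5.
  - 29 in hot toluene should give the bis-angelate formyl enone F6, a substrate that tolerates longer heating.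
  - Luche reduction should give the bis-angelate 7β,17-diol F7.
  - TEMPO/PhI(OAc)2 should give the bis-angelate 7β-hydroxy enal F8.
  - The conditions of step 16 with 22 should lead through the bis-angelate mixed ketal F9 and the bis-angelate allyl dienyl ether F10 directly to 30.

**Step 12 (double 1,2-reduction).**
- What may go wrong:
  - hydride may add in a conjugate sense to the doubly activated C8=C9 bond;
  - facial selectivity at C7 may be insufficient.
- Fallback: no alkylidene dicarbonyl stage, and the formyl carbon is brought in as an electrophile. It sets out from 14 and comes back at 18.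
  - IBX dehydrogenation (DMSO, 70 °C) should give the Δ8(9)-en-7-one F11.
  - α-Iodination (I2, pyridine) should give the 8-iodo enone F12.
  - Luche reduction of this simple enone should give the 8-iodo-7β-ol F13.
  - Deprotonation, iodine–lithium exchange (MeLi, then t-BuLi, THF, −78 °C) and a DMF quench should give 18.

**Further compounds**
F1 | step 16 | (2Z)-4-methoxy-2-methyl-4-oxobut-2-enoic acid | COC(=O)/C=C(/C)C(=O)O
F2 | step 16 | 5-[(2Z)-1-hydroxy-4-methoxy-2-methyl-4-oxobut-2-enylidene]-2,2-dimethyl-1,3-dioxane-4,6-dione | COC(=O)/C=C(/C)C(O)=C1C(=O)OC(C)(C)OC1=O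
F3 | step 16 | 7β-O-[(4Z)-6-methoxy-4-methyl-3,6-dioxohex-4-enoyl] ester of 18 | CC1(C)O[C@@H]2C[C@]3(C)C=C(C=O)[C@@H](OC(=O)CC(=O)/C(C)=C\C(=O)OC)C[C@H]3C(C)(C)[C@@H]2O1
F4 | step 16 | 11-carboxy derivative of 25 (β-keto acid, C11 unassigned) | CC1(C)O[C@@H]2C[C@]3(C)[C@@H](C(C(=O)O)C(=O)/C(C)=C\C(=O)OC)C(C=O)=CC[C@H]3C(C)(C)[C@@H]2O1
F5 | step 19 | 2α,3α-dihydroxy-4,4,10-trimethyl-7-oxo-trans-Δ8(9)-octalin-8-carbaldehyde | O[C@@H]1[C@H](O)C[C@]2(C)C=C(C=O)C(=O)C[C@H]2C1(C)C
F6 | step 19 | 2α,3α-bis(angeloyloxy)-4,4,10-trimethyl-7-oxo-trans-Δ8(9)-octalin-8-carbaldehyde | C/C=C(/C)C(=O)O[C@@H]1[C@H](OC(=O)/C(C)=C\C)C[C@]2(C)C=C(C=O)C(=O)C[C@H]2C1(C)C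
F7 | step 19 | 2α,3α-bis(angeloyloxy)-8-(hydroxymethyl)-4,4,10-trimethyl-trans-Δ8(9)-octalin-7β-ol | C/C=C(/C)C(=O)O[C@@H]1[C@H](OC(=O)/C(C)=C\C)C[C@]2(C)C=C(CO)[C@@H](O)C[C@H]2C1(C)C
F8 | step 19 | 2α,3α-bis(angeloyloxy)-7β-hydroxy-4,4,10-trimethyl-trans-Δ8(9)-octalin-8-carbaldehyde | C/C=C(/C)C(=O)O[C@@H]1[C@H](OC(=O)/C(C)=C\C)C[C@]2(C)C=C(C=O)[C@@H](O)C[C@H]2C1(C)C
F9 | step 19 | mixed ethyl ketal from F8 and 22 (ketal carbon unassigned) | C/C=C(/C)C(=O)O[C@@H]1[C@H](OC(=O)/C(C)=C\C)C[C@]2(C)C=C(C=O)[C@@H](OC(C)(OCC)/C(C)=C\C(=O)OC)C[C@H]2C1(C)C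
F10 | step 19 | allyl dienyl ether from F9 | C/C=C(/C)C(=O)O[C@@H]1[C@H](OC(=O)/C(C)=C\C)C[C@]2(C)C=C(C=O)[C@@H](OC(=C)/C(C)=C\C(=O)OC)C[C@H]2C1(C)C
F11 | step 12 | 2α,3α-isopropylidenedioxy-4,4,10-trimethyl-trans-Δ8(9)-octal-7-one | CC1(C)O[C@@H]2C[C@]3(C)C=CC(=O)C[C@H]3C(C)(C)[C@@H]2O1
F12 | step 12 | 8-iodo derivative of F11 | CC1(C)O[C@@H]2C[C@]3(C)C=C(I)C(=O)C[C@H]3C(C)(C)[C@@H]2O1
F13 | step 12 | 8-iodo-2α,3α-isopropylidenedioxy-4,4,10-trimethyl-trans-Δ8(9)-octalin-7β-ol | CC1(C)O[C@@H]2C[C@]3(C)C=C(I)[C@@H](O)C[C@H]3C(C)(C)[C@@H]2O1
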